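**Assumptions.** Locants follow the terpenoid chain: C1 = ArCH2, C2 = ring CH, C3(Me)=C4, C5, C6(Br), C7 (quaternary), C8, C9, C10(Br), C11 (C–O of the oxane), C12, C13, C14 (ester O), C15 (CMe2–O). On this numbering the target is 2R,6S,7S,10R,11R,14S. In step 3, hydride is assumed to add anti to the allyl group (OH cis to allyl).

## Retrosynthetic overview

1. Phenol MOM removal is last; the 15-membered ring is closed at Ar–C1 by an intramolecular B-alkyl Suzuki coupling, with C2 set by 9-BBN hydroboration of a ring-A exocyclic diene.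
2. The oxane ring and C10–Br/C11–O come from a 6-exo bromoetherification of a Z-C10=C11 alkene by the C15 tertiary alcohol.
3. Three similar-sized fragments are united late: ring-A iodide **10**, Z-vinyl iodide alcohol **17** and benzoic acid **21**, by esterification (C14–O) and then sp3–sp2 Negishi coupling (C9–C10).
4. Ring A comes from cyclohexane-1,3-dione: C-methylation/allylation, CBS desymmetrisation (C6, C7), Appel inversion (C6–Br), α-methylation/Saegusa.
5. Ring order: ring A (carbocycle from the start) → oxane (step 21) → macrolactone ring (step 23).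

## Route

### Ring-A fragment

**Step 1**
Reactants: **1** cyclohexane-1,3-dione
Product: **2** 2-methylcyclohexane-1,3-dione
Conditions: MeI, aq. NaOH, dioxane/H2O, reflux
Reagents that add atoms: MeI (CI)
Why: C-alkylation of the stabilised 1,3-dione enolate; no stereocentre.

**Step 2**
Reactants: **2** 2-methylcyclohexane-1,3-dione
Product: **3** 2-methyl-2-(prop-2-enyl)cyclohexane-1,3-dione
Conditions: allyl bromide, 1 M aq. NaOH, n-Bu4NI (cat.), rt
Reagents that add atoms: allyl bromide (C=CCBr)
Why: C-allylation of the 2-alkyl-1,3-dione enolate with a reactive allylic halide builds the prochiral quaternary carbon (future C7) carrying C8–C9.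

**Step 3**
Reactants: **3** 2-methyl-2-(prop-2-enyl)cyclohexane-1,3-dione
Product: **4** (2R,3R)-3-hydroxy-2-methyl-2-(prop-2-enyl)cyclohexan-1-one (OH cis to allyl)
Conditions: (S)-Me-CBS (20 mol%), catecholborane (1.0 equiv), toluene, −60 °C
Reagents that add atoms: none
Why: CBS desymmetrising mono-reduction: the catalyst gives the 3R carbinol (quaternary carbon as the large group) and attack anti to allyl selects which carbonyl reacts, fixing C7; catecholborane leaves the alkene alone.

**Step 4**
Reactants: **4** (2R,3R)-3-hydroxy-2-methyl-2-(prop-2-enyl)cyclohexan-1-one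
Product: **5** (2S,3S)-3-bromo-2-methyl-2-(prop-2-enyl)cyclohexan-1-one (Br cis to Me, trans to allyl)
Conditions: CBr4, PPh3, toluene, 60 °C
Reagents that add atoms: CBr4 (BrC(Br)(Br)Br)
Why: Appel bromination with SN2 inversion sets C6–Br; the adjacent α-keto quaternary carbon disfavours ionisation and Wagner–Meerwein shift, and there is no α-H for E1cB.

**Step 5**
Reactants: **5** (2S,3S)-3-bromo-2-methyl-2-(prop-2-enyl)cyclohexan-1-one
Product: **6** (2S,3S)-3-bromo-2,6-dimethyl-2-(prop-2-enyl)cyclohexan-1-one (C6 epimers, inconsequential)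
Conditions: LDA, THF, −78 °C; MeI
Reagents that add atoms: MeI (CI)
Why: Enolate alkylation at the only enolisable α-carbon installs the C3 methyl.

**Step 6**
Reactants: **6** (2S,3S)-3-bromo-2,6-dimethyl-2-(prop-2-enyl)cyclohexan-1-one
Product: **7** (5S,6S)-5-bromo-2,6-dimethyl-6-(prop-2-enyl)cyclohex-2-en-1-one
Conditions: LDA, TMSCl, THF, −78 → 0 °C; then Pd(OAc)2, MeCN, rt
Reagents that add atoms: none
Why: Saegusa–Ito dehydrogenation of the regiodefined silyl enol ether gives the endocyclic 2-methyl enone (C3=C4) and removes the scrambled C3 centre.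

**Step 7**
Reactants: **7** (5S,6S)-5-bromo-2,6-dimethyl-6-(prop-2-enyl)cyclohex-2-en-1-one
Product: **8** 2-[(1S,6S)-6-bromo-1,3-dimethyl-2-oxocyclohex-3-en-1-yl]acetaldehyde
Conditions: OsO4 (2 mol%), NaIO4, 2,6-lutidine, dioxane/H2O, rt
Reagents that add atoms: OsO4 (O=[Os](=O)(=O)=O) / NaIO4 ([Na+].[O-]I(=O)(=O)=O) as oxygen source
Why: Lemieux–Johnson cleavage of the electron-rich terminal alkene trims allyl to the C8–C9 unit; the electron-poor trisubstituted enone is not dihydroxylated.

**Step 8**
Reactants: **8** 2-[(1S,6S)-6-bromo-1,3-dimethyl-2-oxocyclohex-3-en-1-yl]acetaldehyde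
Product: **9** (5S,6S)-5-bromo-6-(2-hydroxyethyl)-2,6-dimethylcyclohex-2-en-1-one
Conditions: NaBH4 (0.5 equiv), MeOH/CH2Cl2, −78 °C
Reagents that add atoms: none
Why: Chemoselective hydride reduction of the aldehyde over the hindered, conjugated ketone.

**Step 9**
Reactants: **9** (5S,6S)-5-bromo-6-(2-hydroxyethyl)-2,6-dimethylcyclohex-2-en-1-one
Product: **10** (5S,6S)-5-bromo-6-(2-iodoethyl)-2,6-dimethylcyclohex-2-en-1-one
Conditions: I2, PPh3, imidazole, CH2Cl2, 0 °C
Reagents that add atoms: I2 (II)
Why: Appel-type iodination of the primary alcohol under conditions too weakly basic to trigger vinylogous elimination of the C6 bromide.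

### Z-vinyl iodide fragment

**Step 10**
Reactants: **11** prop-2-yn-1-ol
Product: **12** (Z)-3-iodo-2-methylprop-2-en-1-ol
Conditions: MeMgBr (3 equiv), CuI (10 mol%), THF, −10 °C → rt; then I2, −78 °C → rt
Reagents that add atoms: MeMgBr (C[Mg]Br), I2 (II)
Why: Alkoxide-directed anti-carbomagnesiation gives a cyclic alkenylmagnesium whose iodinolysis places I cis to CH2OH, fixing the Z-C10=C11 geometry.

**Step 11**
Reactants: **12** (Z)-3-iodo-2-methylprop-2-en-1-ol
Product: **13** (Z)-3-bromo-1-iodo-2-methylprop-1-ene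
Conditions: CBr4, PPh3, CH2Cl2, 0 °C
Reagents that add atoms: CBr4 (BrC(Br)(Br)Br)
Why: Appel bromination of the primary allylic alcohol without touching the alkene geometry.

**Step 12**
Reactants: **14** 3-hydroxy-3-methylbutan-2-one
Product: **15** 3-methyl-3-(triethylsilyloxy)butan-2-one
Conditions: TESOTf, 2,6-lutidine, CH2Cl2, 0 °C
Reagents that add atoms: TESOTf (CC[Si](CC)(CC)OS(=O)(=O)C(F)(F)F)
Why: Silylation of the tertiary alcohol (future C15–OH) so that only the C14 hydroxyl is free later.

**Step 13**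
Reactants: **15** 3-methyl-3-(triethylsilyloxy)butan-2-one, **13** (Z)-3-bromo-1-iodo-2-methylprop-1-ene
Product: **16** (Z)-7-iodo-2,6-dimethyl-2-(triethylsilyloxy)hept-6-en-3-one
Conditions: LDA, THF, −78 °C; then **13**, −78 → −20 °C
Reagents that add atoms: none
Why: SN2 alkylation of the only possible (methyl) enolate with the allylic bromide forms C12–C13.

**Step 14**
Reactants: **16** (Z)-7-iodo-2,6-dimethyl-2-(triethylsilyloxy)hept-6-en-3-one
Product: **17** (3S,6Z)-7-iodo-2,6-dimethyl-2-(triethylsilyloxy)hept-6-en-3-ol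
Conditions: (R)-Me-CBS (20 mol%), BH3·SMe2, THF, −30 °C
Reagents that add atoms: none
Why: CBS reduction with CMe2(OTES) as the large group and CH2 as the small group sets 14S under catalyst control.

### Aryl fragment

**Step 15**
Reactants: **18** 2-bromophenol
Product: **19** 2-bromo-4-iodophenol
Conditions: NIS, TsOH (cat.), MeCN, rt
Reagents that add atoms: NIS (O=C1CCC(=O)N1I)
Why: Electrophilic aromatic iodination para to the hydroxyl.

**Step 16**
Reactants: **19** 2-bromo-4-iodophenol
Product: **20** 2-bromo-4-iodo-1-(methoxymethoxy)benzene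
Conditions: MOMCl, i-Pr2NEt, CH2Cl2, 0 °C → rt
Reagents that add atoms: MOMCl (COCCl)
Why: Phenol protection with a small group that tolerates the organometallic and Pd steps.

**Step 17**
Reactants: **20** 2-bromo-4-iodo-1-(methoxymethoxy)benzene
Product: **21** 3-bromo-4-(methoxymethoxy)benzoic acid
Conditions: i-PrMgCl·LiCl, THF, −40 °C; then CO2; NaH2PO4 work-up
Reagents that add atoms: CO2 (O=C=O)
Why: I/Mg exchange is much faster at C–I than C–Br, so carboxylation occurs para to OMOM and keeps the bromide for the Suzuki step.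

### Fragment union and endgame

**Step 18**
Reactants: **17** (3S,6Z)-7-iodo-2,6-dimethyl-2-(triethylsilyloxy)hept-6-en-3-ol, **21** 3-bromo-4-(methoxymethoxy)benzoic acid
Product: **22** (3S,6Z)-7-iodo-2,6-dimethyl-2-(triethylsilyloxy)hept-6-en-3-yl 3-bromo-4-(methoxymethoxy)benzoate
Conditions: 2,4,6-trichlorobenzoyl chloride, Et3N, THF; then **17**, DMAP, toluene, 50 °C
Reagents that add atoms: none
Why: Yamaguchi esterification forms the C14–O ester intermolecularly with retention at C14, where a hindered alcohol can be forced.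

**Step 19**
Reactants: **10** (5S,6S)-5-bromo-6-(2-iodoethyl)-2,6-dimethylcyclohex-2-en-1-one, **22** the vinyl iodide benzoate
Product: **23** (3S,6Z)-9-[(1S,6S)-6-bromo-1,3-dimethyl-2-oxocyclohex-3-en-1-yl]-2,6-dimethyl-2-(triethylsilyloxy)non-6-en-3-yl 3-bromo-4-(methoxymethoxy)benzoate
Conditions: **10**, Zn dust (TMSCl/BrCH2CH2Br-activated), LiCl, THF, 25 °C; then **22**, PdCl2(dppf) (5 mol%), THF/NMP, 40 °C
Reagents that add atoms: none
Why: Negishi sp3–sp2 coupling forms C9–C10 with retention of Z geometry; Zn inserts into the primary C–I only, and Pd adds to the vinyl iodide in preference to the aryl bromide.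

**Step 20**
Reactants: **23** the Negishi product
Product: **24** the C15 tertiary alcohol: (3S,6Z)-9-[(1S,6S)-6-bromo-1,3-dimethyl-2-oxocyclohex-3-en-1-yl]-2-hydroxy-2,6-dimethylnon-6-en-3-yl 3-bromo-4-(methoxymethoxy)benzoate
Conditions: HF·pyridine, pyridine/THF, 0 °C → rt
Reagents that add atoms: none
Why: Fluoride desilylation of the TES ether; MOM, ester, enone and bromide are untouched.

**Step 21**
Reactants: **24** the C15 tertiary alcohol
Product: **25** (3S,6R)-6-{(1R)-1-bromo-3-[(1S,6S)-6-bromo-1,3-dimethyl-2-oxocyclohex-3-en-1-yl]propyl}-2,2,6-trimethyloxan-3-yl 3-bromo-4-(methoxymethoxy)benzoate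
Conditions: NBS (1.1 equiv), CH2Cl2, 4 Å MS, −20 → 0 °C, dark
Reagents that add atoms: NBS (O=C1CCC(=O)N1Br)
Why: 6-exo bromoetherification at the only nucleophilic alkene (the enone is inert); anti addition across the Z-alkene gives 10R,11R, via a chair transition state with the C14 aroyloxy group and C10 equatorial and the C11 methyl axial.

**Step 22**
Reactants: **25** the bromo-oxane enone
Product: **26** (3S,6R)-6-{(1R)-1-bromo-3-[(1S,6S)-6-bromo-1,3-dimethyl-2-methylidenecyclohex-3-en-1-yl]propyl}-2,2,6-trimethyloxan-3-yl 3-bromo-4-(methoxymethoxy)benzoate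
Conditions: Tebbe reagent (1.2 equiv, 0.5 M in toluene), pyridine (cat.), THF, −40 → 0 °C; quench with wet Et2O, filter through basic alumina
Reagents that add atoms: Tebbe reagent (C[Al-]1(C)C[Ti](C2C=CC=C2)(C2C=CC=C2)[Cl+]1)
Why: Tebbe methylenation (titanium methylidene, [2+2]/retro-[2+2]) is non-basic and converts the hindered ketone to the exocyclic C1=C2 alkene faster than it attacks the aryl ester, avoiding loss of either secondary bromide; zinc-based methylenation is not used because Zn metal could reductively open the β-bromo ether.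

**Step 23**
Reactants: **26** the bromo-oxane exocyclic diene
Product: **27** O-methoxymethyl ether of the target (15-membered macrolide, 2R)
Conditions: 9-BBN-H (2 equiv), THF, 0 °C → rt; then syringe-pump addition to PdCl2(dppf) (20 mol%), AsPh3, Cs2CO3, DMF/THF/H2O, 50 °C, 2 mM
Reagents that add atoms: none
Why: 9-BBN adds to the terminal C1 of the s-trans diene from the face anti to the axial C7 methyl (C6–Br equatorial), placing H on C2 (2R), and intramolecular B-alkyl Suzuki–Miyaura coupling with the aryl bromide closes the macrocycle.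

**Step 24**
Reactants: **27** O-methoxymethyl ether of the target
Product: **28** target
Conditions: TMSOTf, 2,2′-bipyridyl, CH2Cl2, 0 °C; then H2O
Reagents that add atoms: none
Why: Buffered silyl-triflate cleavage of the aryl MOM acetal under near-neutral conditions, avoiding acid-promoted chroman formation onto C3=C4.

## Compound list

1 | cyclohexane-1,3-dione | O=C1CCCC(=O)C1 | starting material
2 | 2-methylcyclohexane-1,3-dione | CC1C(=O)CCCC1=O | intermediate
3 | 2-methyl-2-(prop-2-enyl)cyclohexane-1,3-dione | C=CCC1(C)C(=O)CCCC1=O | intermediate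
4 | (2R,3R)-3-hydroxy-2-methyl-2-(prop-2-enyl)cyclohexan-1-one | C1CC[C@@H](O)[C@@](C)(CC=C)C1=O | intermediate
5 | (2S,3S)-3-bromo-2-methyl-2-(prop-2-enyl)cyclohexan-1-one | C1CC[C@H](Br)[C@@](C)(CC=C)C1=O | intermediate
6 | (2S,3S)-3-bromo-2,6-dimethyl-2-(prop-2-enyl)cyclohexan-1-one (C6 epimers) | CC1CC[C@H](Br)[C@@](C)(CC=C)C1=O | intermediate
7 | (5S,6S)-5-bromo-2,6-dimethyl-6-(prop-2-enyl)cyclohex-2-en-1-one | CC1=CC[C@H](Br)[C@@](C)(CC=C)C1=O | intermediate
8 | 2-[(1S,6S)-6-bromo-1,3-dimethyl-2-oxocyclohex-3-en-1-yl]acetaldehyde | CC1=CC[C@H](Br)[C@@](C)(CC=O)C1=O | intermediate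
9 | (5S,6S)-5-bromo-6-(2-hydroxyethyl)-2,6-dimethylcyclohex-2-en-1-one | CC1=CC[C@H](Br)[C@@](C)(CCO)C1=O | intermediate
10 | (5S,6S)-5-bromo-6-(2-iodoethyl)-2,6-dimethylcyclohex-2-en-1-one | CC1=CC[C@H](Br)[C@@](C)(CCI)C1=O | intermediate
11 | prop-2-yn-1-ol | C#CCO | starting material
12 | (Z)-3-iodo-2-methylprop-2-en-1-ol | OC/C(C)=C\I | intermediate
13 | (Z)-3-bromo-1-iodo-2-methylprop-1-ene | BrC/C(C)=C\I | intermediate
14 | 3-hydroxy-3-methylbutan-2-one | CC(=O)C(C)(C)O | starting material
15 | 3-methyl-3-(triethylsilyloxy)butan-2-one | CC(=O)C(C)(C)O[Si](CC)(CC)CC | intermediate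
16 | (Z)-7-iodo-2,6-dimethyl-2-(triethylsilyloxy)hept-6-en-3-one | I/C=C(C)\CCC(=O)C(C)(C)O[Si](CC)(CC)CC | intermediate
17 | (3S,6Z)-7-iodo-2,6-dimethyl-2-(triethylsilyloxy)hept-6-en-3-ol | I/C=C(C)\CC[C@H](O)C(C)(C)O[Si](CC)(CC)CC | intermediate
18 | 2-bromophenol | Oc1ccccc1Br | starting material
19 | 2-bromo-4-iodophenol | Oc1ccc(I)cc1Br | intermediate
20 | 2-bromo-4-iodo-1-(methoxymethoxy)benzene | COCOc1ccc(I)cc1Br | intermediate
21 | 3-bromo-4-(methoxymethoxy)benzoic acid | COCOc1ccc(C(=O)O)cc1Br | intermediate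
22 | (3S,6Z)-7-iodo-2,6-dimethyl-2-(triethylsilyloxy)hept-6-en-3-yl 3-bromo-4-(methoxymethoxy)benzoate | I/C=C(C)\CC[C@H](OC(=O)c1ccc(OCOC)c(Br)c1)C(C)(C)O[Si](CC)(CC)CC | intermediate
23 | Negishi product (enone, Z-alkene, OTES; name in step 19) | CC1=CC[C@H](Br)[C@@](C)(CC/C=C(C)\CC[C@H](OC(=O)c2ccc(OCOC)c(Br)c2)C(C)(C)O[Si](CC)(CC)CC)C1=O | intermediate
24 | C15 tertiary alcohol of 23 (name in step 20) | CC1=CC[C@H](Br)[C@@](C)(CC/C=C(C)\CC[C@H](OC(=O)c2ccc(OCOC)c(Br)c2)C(C)(C)O)C1=O | intermediate
25 | bromo-oxane enone (name in step 21) | CC1=CC[C@H](Br)[C@@](C)(CC[C@@H](Br)[C@@]3(C)CC[C@H](OC(=O)c2ccc(OCOC)c(Br)c2)C(C)(C)O3)C1=O | intermediate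
26 | bromo-oxane exocyclic diene (name in step 22) | CC1=CC[C@H](Br)[C@@](C)(CC[C@@H](Br)[C@@]3(C)CC[C@H](OC(=O)c2ccc(OCOC)c(Br)c2)C(C)(C)O3)C1=C | intermediate
27 | O-MOM ether of the target | CC1=CC[C@H](Br)[C@@]2(C)CC[C@@H](Br)[C@@]3(C)CC[C@H](OC(=O)c4ccc(OCOC)c(c4)C[C@H]12)C(C)(C)O3 | intermediate
28 | target | CC1=CC[C@H](Br)[C@@]2(C)CC[C@@H](Br)[C@@]3(C)CC[C@H](OC(=O)c4ccc(O)c(c4)C[C@H]12)C(C)(C)O3 | target

## Totals

Total step count: 24.
Longest linear sequence: 15 steps (steps 1–9, then 19–24).

## Three steps most likely to fail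

1. **Step 4 (Appel inversion at the neopentyl secondary carbinol).** SN2 may lose to elimination or a 1,2-shift. Fallback: stop relying on displacement and install the bromine while forming ring A, by a bromonium-initiated (e.g. BDSB) cyclisation of an acyclic (E)-1,5-diene precursor, then resolve.

2. **Step 21 (bromoetherification).** The C10/C11 facial selectivity relative to C14 rests on a chair transition-state argument and could be poor. Fallback: a stereospecific epoxide route — use the E-vinyl iodide (Zr-catalysed carboalumination/iodination of the corresponding alkyne), Shi epoxidation after coupling, acid-catalysed 6-exo epoxide opening by C15–OH to set C11 under reagent control, then convert C10–OH to bromide with inversion.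

3. **Step 23 (hydroboration/B-alkyl Suzuki macrocyclisation).** Both the C2 facial selectivity and the 15-membered ring closure are uncertain. Fallback: hydroborate and Suzuki-couple the ring-A diene intermolecularly with an ester of acid **21** before fragment union (C2 epimers separable at that stage), then close the ring by Yamaguchi/Shiina macrolactonisation at C14–OH.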